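## Retrosynthetic overview

1. Target 13 is cut at the C2–aryl bond into 6‑geranyl‑5‑hydroxy‑7‑methoxychromone 11 and 3,4‑dimethoxyphenylboronic acid 12. This bond is made last by an enantioselective Rh(I)/chiral‑diene 1,4‑arylation, which also sets C2 (S), the only stereocentre.
2. Enabling feature: the C2=C3–C4=O vinylogous‑ester enone of the flat 4‑pyranone ring (ring C). C2 is an unsubstituted β‑carbon with two enantiotopic faces, it is the only electrophilic carbon next to O1, and the 5‑OH···O=C4 hydrogen bond activates the enone.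
3. 11 comes from 6‑iodochromone 6 and geranylstannane 10 (Stille coupling at C6). 6 comes from chromone 4 by iodination ortho to the chelated 5‑OH. 10 comes from geranyl chloride 7 and Bu3SnH 8.
4. 4 comes from the mirror‑symmetric 2,6‑dihydroxy‑4‑methoxyacetophenone 1 and DMF‑DMA 2; the symmetry makes the ring closure unambiguous.
5. Ring order: rings A and B are bought; ring C (pyranone) is closed in step 1; no ring is formed afterwards.

Key step: step 5

Remark: the target is read as the 2S flavanone with an (E)-geranyl group at C6; the sense of induction of the diene ligand is taken by analogy with cyclohex‑2‑enone and is to be checked, the antipodal ligand being used if needed.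

## Route

Step 1
Reactants: 1 1‑(2,6‑dihydroxy‑4‑methoxyphenyl)ethan‑1‑one; 2 N,N‑dimethylformamide dimethyl acetal
Product: 4 5‑hydroxy‑7‑methoxy‑4H‑chromen‑4‑one, via enaminone 3 (not isolated)
Conditions: DMF‑DMA (1.5 equiv), toluene, 90 °C; then AcOH, 80 °C
Reagents that add atoms: N,N‑dimethylformamide dimethyl acetal 2, COC(OC)N(C)C
Why: Aminomethylenation of the acetyl CH3 gives enaminone 3, and on acidification one of the two equivalent ortho phenols adds to the β‑carbon (6‑endo oxa‑Michael) with loss of dimethylamine, so a single chromone forms and the other phenol remains as the chelated 5‑OH (enaminone route to chromones).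

Step 2
Reactants: 4 5‑hydroxy‑7‑methoxy‑4H‑chromen‑4‑one; 5 benzyltrimethylammonium dichloroiodate
Product: 6 5‑hydroxy‑6‑iodo‑7‑methoxy‑4H‑chromen‑4‑one
Conditions: BnMe3N+ ICl2− (1.05 equiv), CaCO3, CH2Cl2/MeOH (5:2), rt
Reagents that add atoms: benzyltrimethylammonium dichloroiodate 5, C[N+](C)(C)Cc1ccccc1.Cl[I-]Cl
Why: Electrophilic aromatic iodination in which the free, carbonyl‑chelated 5‑OH should direct the iodine to its ortho carbon C6, as known for 5‑hydroxy‑7‑alkoxyflavones with this reagent, while C3 of the vinylogous ester is far less nucleophilic and CaCO3 takes up the HCl.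

Step 3
Reactants: 7 geranyl chloride, (2E)-1‑chloro‑3,7‑dimethylocta‑2,6‑diene; 8 tributyltin hydride
Product: 10 tributyl[(2E)-3,7‑dimethylocta‑2,6‑dien‑1‑yl]stannane, via tributylstannyllithium 9 (not isolated)
Conditions: LDA (1.05 equiv), THF, 0 °C; then 7, −78 °C → rt
Reagents that add atoms: tributyltin hydride 8, CCCC[SnH](CCCC)CCCC
Why: LDA deprotonates Bu3SnH to the stannyl anion 9, which displaces the primary allylic chloride by SN2 at the unhindered CH2, so the (E)-olefin is carried over without allylic transposition (stannyl anion alkylation).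

Step 4
Reactants: 6 5‑hydroxy‑6‑iodo‑7‑methoxy‑4H‑chromen‑4‑one; 10 tributyl[(2E)-3,7‑dimethylocta‑2,6‑dien‑1‑yl]stannane
Product: 11 6‑[(2E)-3,7‑dimethylocta‑2,6‑dien‑1‑yl]‑5‑hydroxy‑7‑methoxy‑4H‑chromen‑4‑one
Conditions: 10 (1.3 equiv), Pd(PPh3)4 (5 mol%), DMF, 80 °C, degassed
Reagents that add atoms: tributyl[(2E)-3,7‑dimethylocta‑2,6‑dien‑1‑yl]stannane 10, CCCC[Sn](CCCC)(CCCC)C/C=C(\C)CCC=C(C)C
Why: Stille coupling, in which oxidative addition of C6–I to Pd(0), allyl transfer from tin and reductive elimination at the less substituted allyl terminus should give the linear geranyl arene with E geometry retained, the chelated phenol and the pyranone enone being spectators.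

Step 5
Reactants: 11 6‑[(2E)-3,7‑dimethylocta‑2,6‑dien‑1‑yl]‑5‑hydroxy‑7‑methoxy‑4H‑chromen‑4‑one; 12 (3,4‑dimethoxyphenyl)boronic acid
Product: 13 (2S)-2‑(3,4‑dimethoxyphenyl)‑6‑[(2E)-3,7‑dimethylocta‑2,6‑dien‑1‑yl]‑5‑hydroxy‑7‑methoxy‑2,3‑dihydro‑4H‑chromen‑4‑one
Conditions: [RhCl(C2H4)2]2 (2.5 mol%), (S,S)-Ph‑bod* (5.5 mol%), aq. KOH (10 mol%), 12 (3 equiv), 1,4‑dioxane/H2O (10:1), 30 °C
Reagents that add atoms: (3,4‑dimethoxyphenyl)boronic acid 12, COc1ccc(B(O)O)cc1OC
Why: Hayashi–Miyaura asymmetric 1,4‑addition: the aryl group of 12 is transmetalated to the hydroxo‑rhodium(I)–diene complex, the aryl–Rh species binds C2=C3 of 11 and inserts it syn (enantio‑determining), placing the aryl carbon on C2 and Rh on C3 as an oxa‑π‑allyl enolate, and water protonates this to release 13 and regenerate Rh–OH. The closest known reaction type is the rhodium/chiral‑diene (or electron‑poor bisphosphine) conjugate arylation of chromones to flavanones, which is also known for 5,7‑dioxygenated chromones. No ring is closed: the pyranone ring of 11 is kept and only brought to the 2,3‑dihydro level, so no mode of cyclisation has to be controlled. The single stereocentre C2 is set by the C2‑symmetric diene, whose phenyl groups leave one enantiotopic face of the flat benzopyranone open; the (S,S)-ligand is expected, by analogy with cyclohex‑2‑enone, to give 2S. The step needs 1,4‑ over 1,2‑addition (secured by Rh(I) and the vinylogous‑ester character of C4), inertness of the two unactivated trisubstituted geranyl alkenes (they do not compete with the chelating diene or the enone), and no retro‑oxa‑Michael opening of the 5‑hydroxyflavanone (secured by the nearly neutral, boronic‑acid‑buffered medium at low temperature). The 5‑OH···O=C4 hydrogen bond keeps the phenol internally engaged and offsets the donor effect of the 7‑OMe on the enone.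

## Compound list

1 | 1‑(2,6‑dihydroxy‑4‑methoxyphenyl)ethan‑1‑one | CC(=O)c1c(O)cc(OC)cc1O | starting material
2 | N,N‑dimethylformamide dimethyl acetal | COC(OC)N(C)C | starting material
3 | (E)-1‑(2,6‑dihydroxy‑4‑methoxyphenyl)‑3‑(dimethylamino)prop‑2‑en‑1‑one (not isolated) | CN(C)/C=C/C(=O)c1c(O)cc(OC)cc1O | intermediate
4 | 5‑hydroxy‑7‑methoxy‑4H‑chromen‑4‑one | COc1cc(O)c2c(c1)occc2=O | intermediate
5 | benzyltrimethylammonium dichloroiodate | C[N+](C)(C)Cc1ccccc1.Cl[I-]Cl | starting material
6 | 5‑hydroxy‑6‑iodo‑7‑methoxy‑4H‑chromen‑4‑one | COc1cc2occc(=O)c2c(O)c1I | intermediate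
7 | geranyl chloride, (2E)-1‑chloro‑3,7‑dimethylocta‑2,6‑diene | ClC/C=C(\C)CCC=C(C)C | starting material
8 | tributyltin hydride | CCCC[SnH](CCCC)CCCC | starting material
9 | tributylstannyllithium (not isolated) | [Li][Sn](CCCC)(CCCC)CCCC | intermediate
10 | tributyl[(2E)-3,7‑dimethylocta‑2,6‑dien‑1‑yl]stannane | CCCC[Sn](CCCC)(CCCC)C/C=C(\C)CCC=C(C)C | intermediate
11 | 6‑[(2E)-3,7‑dimethylocta‑2,6‑dien‑1‑yl]‑5‑hydroxy‑7‑methoxy‑4H‑chromen‑4‑one | COc1cc2occc(=O)c2c(O)c1C/C=C(\C)CCC=C(C)C | intermediate
12 | (3,4‑dimethoxyphenyl)boronic acid | COc1ccc(B(O)O)cc1OC | starting material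
13 | (2S)-2‑(3,4‑dimethoxyphenyl)‑6‑[(2E)-3,7‑dimethylocta‑2,6‑dien‑1‑yl]‑5‑hydroxy‑7‑methoxy‑2,3‑dihydro‑4H‑chromen‑4‑one | COc1ccc([C@@H]2CC(=O)c3c(cc(OC)c(C/C=C(\C)CCC=C(C)C)c3O)O2)cc1OC | target

## Step count and risks

Total step count: 5. Longest linear sequence: 4 (steps 1, 2, 4, 5); step 3 is a one‑step side branch.

Steps most likely to fail:

Step 5 (key step). The phenol may sit on rhodium as a phenoxide and slow insertion into an already electron‑rich chromone. The electron‑rich boronic acid may be consumed by protodeboronation. The enantiomeric purity may erode through reversible ring opening of the 5‑hydroxyflavanone, or the facial discrimination may be insufficient. The fallback sets out from 11 and comes back at 13. The phenol is masked (MOMCl, i‑Pr2NEt, CH2Cl2, reflux) as 6‑geranyl‑7‑methoxy‑5‑(methoxymethoxy)chromone F1. The same Rh/diene arylation with 12 on this neutral vinylogous ester, where neither a phenoxide nor a chelated 5‑hydroxyflavanone can form, should give (2S)-2‑(3,4‑dimethoxyphenyl)‑6‑geranyl‑7‑methoxy‑5‑(methoxymethoxy)chroman‑4‑one F2. Brief treatment with HCl in MeOH (rt to 40 °C), under which a flavanone C2 centre is configurationally stable, then frees the 5‑OH and gives 13.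

Step 4. The allyl group may couple through its substituted terminus (branched isomer). The E geometry may be lost by η3–η1–η3 isomerisation on palladium. Oxidative addition at the doubly ortho‑substituted iodide may be slow, leading to protodeiodination. The fallback avoids allyl–palladium species altogether; it sets out from 1 and comes back at 11.
- C‑alkylation of the symmetric ketone 1 with geranyl bromide (DBU, THF, rt; SN2, E retained) can give only one mono‑C‑alkyl isomer, 1‑(3‑geranyl‑2,6‑dihydroxy‑4‑methoxyphenyl)ethanone F3.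
- TIPSCl/imidazole (DMF, 0 °C) should silylate the phenol that still has a free ortho position, giving the mono‑TIPS ether F4.
- MOMCl/NaH (THF, 0 °C) caps the hindered phenol next to the geranyl group, giving the MOM/TIPS‑protected ketone F5.
- DMF‑DMA (toluene, 100 °C) gives the protected enaminone F6.
- TBAF (THF, rt) removes the silyl group to the free‑phenol enaminone F7 (not isolated), which can close only through the liberated oxygen, with loss of dimethylamine, to the MOM chromone F1.
- HCl/MeOH removes the acetal to give 11; alternatively F1 is taken directly into the fallback for step 5.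

Step 2. The iodine may enter at C8 (para to the phenol) or at C3 of the pyranone, or a second iodination may follow. The fallback sets out from 4 and comes back at 11, bypassing steps 2–4. NaH (1.0 equiv) in toluene converts 4 into sodium 7‑methoxy‑4‑oxo‑4H‑chromen‑5‑olate F8 (suspension, not isolated), which is treated with geranyl bromide (rt → 60 °C). In the non‑polar medium the tight ion pair should deliver the allylic halide by SN2 to the carbon ortho to the phenoxide oxygen (C6), the classical ortho C‑allylation of metal phenoxides, with the E‑olefin intact. The O‑geranyl ether expected as by‑product is removed by chromatography.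

Further compounds
F1 | step 5 | 6‑[(2E)-3,7‑dimethylocta‑2,6‑dien‑1‑yl]‑7‑methoxy‑5‑(methoxymethoxy)‑4H‑chromen‑4‑one | COCOc1c(C/C=C(\C)CCC=C(C)C)c(OC)cc2occc(=O)c12
F2 | step 5 | (2S)-2‑(3,4‑dimethoxyphenyl)‑6‑[(2E)-3,7‑dimethylocta‑2,6‑dien‑1‑yl]‑7‑methoxy‑5‑(methoxymethoxy)‑2,3‑dihydro‑4H‑chromen‑4‑one | COc1ccc([C@@H]2CC(=O)c3c(cc(OC)c(C/C=C(\C)CCC=C(C)C)c3OCOC)O2)cc1OC
F3 | step 4 | 1‑{3‑[(2E)-3,7‑dimethylocta‑2,6‑dien‑1‑yl]‑2,6‑dihydroxy‑4‑methoxyphenyl}ethan‑1‑one | CC(=O)c1c(O)cc(OC)c(C/C=C(\C)CCC=C(C)C)c1O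
F4 | step 4 | 1‑{3‑[(2E)-3,7‑dimethylocta‑2,6‑dien‑1‑yl]‑2‑hydroxy‑4‑methoxy‑6‑(triisopropylsilyloxy)phenyl}ethan‑1‑one | CC(=O)c1c(O[Si](C(C)C)(C(C)C)C(C)C)cc(OC)c(C/C=C(\C)CCC=C(C)C)c1O
F5 | step 4 | 1‑{3‑[(2E)-3,7‑dimethylocta‑2,6‑dien‑1‑yl]‑4‑methoxy‑2‑(methoxymethoxy)‑6‑(triisopropylsilyloxy)phenyl}ethan‑1‑one | CC(=O)c1c(O[Si](C(C)C)(C(C)C)C(C)C)cc(OC)c(C/C=C(\C)CCC=C(C)C)c1OCOC
F6 | step 4 | (E)-3‑(dimethylamino)‑1‑{3‑[(2E)-3,7‑dimethylocta‑2,6‑dien‑1‑yl]‑4‑methoxy‑2‑(methoxymethoxy)‑6‑(triisopropylsilyloxy)phenyl}prop‑2‑en‑1‑one | CN(C)/C=C/C(=O)c1c(O[Si](C(C)C)(C(C)C)C(C)C)cc(OC)c(C/C=C(\C)CCC=C(C)C)c1OCOC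
F7 | step 4 | (E)-3‑(dimethylamino)‑1‑{3‑[(2E)-3,7‑dimethylocta‑2,6‑dien‑1‑yl]‑6‑hydroxy‑4‑methoxy‑2‑(methoxymethoxy)phenyl}prop‑2‑en‑1‑one (not isolated) | CN(C)/C=C/C(=O)c1c(O)cc(OC)c(C/C=C(\C)CCC=C(C)C)c1OCOC
F8 | step 2 | sodium 7‑methoxy‑4‑oxo‑4H‑chromen‑5‑olate (not isolated) | COc1cc([O-])c2c(c1)occc2=O.[Na+]
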